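C8 carries a methyl and the ether oxygen and sits beside the contiguous stereocentres C9, C10 and C5 of ring B, so C5–C6–C7–C8 with that oxygen is read as a 2‑methylfuran and C9–C10 as an (E)‑enal (labdane numbering).
Rings A and B are closed together by an intramolecular furan Diels–Alder reaction (bonds C5–C10 and C8–C9, four stereocentres), steered by the single C3 silyloxy centre.
The oxygen bridge is then opened at C5 only: the endo C11 hydroxyl displaces it in an SN2′ sense, the temporary C7–O bond is reduced off and C5=C6 is hydrogenated, so C8 keeps its α‑oxygen.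
Ring C (the oxocane) is closed last by ring‑closing metathesis of an 8‑O‑allyl ether with a C13 isopropenyl group; 3β‑Br comes from 3α‑OH by inversion and the 13,14‑epoxide from the Z‑oxocene.
The precursor is built from 2‑methylfuran, ethyl 2‑bromo‑2‑methylpropanoate and an (E)‑C5 allylic bromide from prenol, with a CBS reduction setting C3.

Key step: step 11

Assumption: the SMILES is read as (3S,5R,8R,9R,10S,13R,14S)‑3‑bromo‑8,15:13,14‑diepoxylabdane (3β‑Br, 5α‑H, 8α‑O, 9α‑H, 10β‑CH3); labdane numbering is used for all intermediates and TBS stands for tert‑butyldimethylsilyl.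

Step 1
Reactants: 1 2‑methylfuran; 2 ethyl 2‑bromo‑2‑methylpropanoate
Product: 3 ethyl 2‑methyl‑2‑(5‑methylfuran‑2‑yl)propanoate
Conditions: fac‑Ir(ppy)3 (1 mol %), K2HPO4, MeCN, blue LEDs, rt, 1 in excess
Reagents that add atoms: none
Why: the photoredox‑generated tertiary α‑ester radical should add to the free α‑position of 2‑methylfuran and the adduct radical is oxidised and deprotonated back to the furan (homolytic aromatic substitution of an electron‑rich heteroarene by an α‑bromo carbonyl compound).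

Step 2
Reactants: 3 ethyl 2‑methyl‑2‑(5‑methylfuran‑2‑yl)propanoate
Product: 5 3‑methyl‑3‑(5‑methylfuran‑2‑yl)butan‑2‑one, via Weinreb amide 4 (not isolated)
Conditions: MeNH(OMe)·HCl, i‑PrMgCl, THF, −15 °C → rt; then MeMgBr, 0 °C → rt
Reagents that add atoms: methylmagnesium bromide, C[Mg]Br; N,O‑dimethylhydroxylamine hydrochloride, CNOC.Cl (its atoms stay only in 4)
Why: the magnesium amide should convert the ester, which has no α‑hydrogen, into the Weinreb amide, whose chelated adduct with MeMgBr stops at the ketone (one‑pot Weinreb ketone synthesis).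

Step 3
Reactants: 6 3‑methylbut‑2‑en‑1‑ol (prenol)
Product: 7 tert‑butyldimethyl[(3‑methylbut‑2‑en‑1‑yl)oxy]silane
Conditions: TBSCl, imidazole, CH2Cl2, 0 °C → rt
Reagents that add atoms: tert‑butyldimethylsilyl chloride, CC(C)(C)[Si](C)(C)Cl
Why: routine silylation of a primary alcohol.

Step 4
Reactants: 7 tert‑butyldimethyl[(3‑methylbut‑2‑en‑1‑yl)oxy]silane
Product: 8 (E)‑4‑[(tert‑butyldimethylsilyl)oxy]‑2‑methylbut‑2‑en‑1‑ol
Conditions: SeO2 (cat.), t‑BuOOH, CH2Cl2, rt
Reagents that add atoms: tert‑butyl hydroperoxide, CC(C)(C)OO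
Why: SeO2 allylic oxidation (ene reaction then [2,3]‑shift) of a trisubstituted alkene attacks the methyl group trans to the chain, so the E allylic alcohol should result.

Step 5
Reactants: 8 (E)‑4‑[(tert‑butyldimethylsilyl)oxy]‑2‑methylbut‑2‑en‑1‑ol
Product: 9 (E)‑[(4‑bromo‑3‑methylbut‑2‑en‑1‑yl)oxy](tert‑butyl)dimethylsilane
Conditions: CBr4, PPh3, CH2Cl2, 0 °C
Reagents that add atoms: carbon tetrabromide, BrC(Br)(Br)Br
Why: Appel bromination of a primary allylic alcohol proceeds by SN2 without allylic transposition or loss of the E geometry.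

Step 6
Reactants: 5 3‑methyl‑3‑(5‑methylfuran‑2‑yl)butan‑2‑one; 9 (E)‑[(4‑bromo‑3‑methylbut‑2‑en‑1‑yl)oxy](tert‑butyl)dimethylsilane
Product: 10 (E)‑8‑[(tert‑butyldimethylsilyl)oxy]‑2,6‑dimethyl‑2‑(5‑methylfuran‑2‑yl)oct‑6‑en‑3‑one
Conditions: LiN(i‑Pr)2, THF, −78 °C; then 9, DMPU, −78 → −20 °C
Reagents that add atoms: none
Why: the ketone can enolise only towards its methyl group, and SN2 alkylation of that lithium enolate by the primary allylic bromide carries the E alkene over unchanged (enolate alkylation).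

Step 7
Reactants: 10 (E)‑8‑[(tert‑butyldimethylsilyl)oxy]‑2,6‑dimethyl‑2‑(5‑methylfuran‑2‑yl)oct‑6‑en‑3‑one
Product: 11 (3S,6E)‑8‑[(tert‑butyldimethylsilyl)oxy]‑2,6‑dimethyl‑2‑(5‑methylfuran‑2‑yl)oct‑6‑en‑3‑ol
Conditions: (R)‑2‑methyl‑CBS‑oxazaborolidine (0.2 equiv), BH3·SMe2, THF, −20 °C; MeOH
Reagents that add atoms: none
Why: Corey–Bakshi–Shibata reduction, in which the quaternary furyl‑bearing carbon acts as the large group and the primary chain as the small one, so the (R)‑catalyst should deliver hydride to give the (S)‑carbinol (future C3).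

Step 8
Reactants: 11 (3S,6E)‑8‑[(tert‑butyldimethylsilyl)oxy]‑2,6‑dimethyl‑2‑(5‑methylfuran‑2‑yl)oct‑6‑en‑3‑ol
Product: 12 (3S,6E)‑3,8‑bis[(tert‑butyldimethylsilyl)oxy]‑2,6‑dimethyl‑2‑(5‑methylfuran‑2‑yl)oct‑6‑ene
Conditions: TBSOTf, 2,6‑lutidine, CH2Cl2, 0 °C
Reagents that add atoms: tert‑butyldimethylsilyl trifluoromethanesulfonate, CC(C)(C)[Si](C)(C)OS(=O)(=O)C(F)(F)F
Why: the silyl triflate is reactive enough to silylate the hindered neopentyl‑type secondary alcohol.

Step 9
Reactants: 12 (3S,6E)‑3,8‑bis[(tert‑butyldimethylsilyl)oxy]‑2,6‑dimethyl‑2‑(5‑methylfuran‑2‑yl)oct‑6‑ene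
Product: 13 (2E,6S)‑6‑[(tert‑butyldimethylsilyl)oxy]‑3,7‑dimethyl‑7‑(5‑methylfuran‑2‑yl)oct‑2‑en‑1‑ol
Conditions: PPTS (cat.), MeOH, rt
Reagents that add atoms: none
Why: acid‑catalysed methanolysis should remove the primary allylic silyl ether far faster than the secondary one flanked by the quaternary carbon (selective desilylation).

Step 10
Reactants: 13 (2E,6S)‑6‑[(tert‑butyldimethylsilyl)oxy]‑3,7‑dimethyl‑7‑(5‑methylfuran‑2‑yl)oct‑2‑en‑1‑ol
Product: 14 (2E,6S)‑6‑[(tert‑butyldimethylsilyl)oxy]‑3,7‑dimethyl‑7‑(5‑methylfuran‑2‑yl)oct‑2‑enal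
Conditions: MnO2, CH2Cl2, rt
Reagents that add atoms: none
Why: MnO2 oxidises the allylic alcohol to the enal under neutral conditions that leave the E geometry and the furan untouched.

Step 11
Reactants: 14 (2E,6S)‑6‑[(tert‑butyldimethylsilyl)oxy]‑3,7‑dimethyl‑7‑(5‑methylfuran‑2‑yl)oct‑2‑enal
Product: 15 3β‑TBSO‑5α,8α‑epoxydrim‑6‑en‑11‑al (7‑oxanorbornene cycloadduct: oxygen bridge C5–O–C8 on the α face; C6=C7; 10β‑CH3; 9β‑CHO endo)
Conditions: Me2AlCl (1.5 equiv), CH2Cl2, −78 → −40 °C; quenched and worked up cold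
Reagents that add atoms: none
Why: Me2AlCl binds the aldehyde and lowers the LUMO of the (E)‑enal, and the furan adds across its 2,5‑positions in a concerted but asynchronous [4+2] in which the C5–C10 bond (furan α‑carbon to the enal β‑carbon) runs ahead of C8–C9; the closest known reaction is the Lewis‑acid‑promoted intramolecular Diels–Alder reaction of furans tethered by four atoms to an enone, here stretched to a β,β‑disubstituted enal and a quaternary tether carbon. Ring A closes as a six‑membered chair through the tether C4–C3–C2–C1 with the tether exo (syn to the oxygen bridge), the only mode a six‑membered ring fused at C5–C10 tolerates, and ring B closes as the boat of the 7‑oxanorbornene. Because the addition is suprafacial on both partners, the E geometry places the C10 methyl and the formyl group endo (β) and the C9 hydrogen exo (α), while C5 and C8 receive the bridge oxygen on the α face. The absolute sense comes from C3: in the chair‑like transition state the silyloxy group sits equatorial, since the axial position would be 1,3‑diaxial to the forming C5–O bridge bond, so the (S) centre selects the furan face that gives the 5α,8α‑bridged, 10β‑methyl adduct. The step needs this facial selectivity, the exo‑tether mode and an equilibrium on the adduct side; the gem‑dimethyl group at C4, the low temperature and the immediate reduction of the aldehyde in step 12 are relied on for the last point.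

Step 12
Reactants: 15 3β‑TBSO‑5α,8α‑epoxydrim‑6‑en‑11‑al
Product: 16 3β‑TBSO‑5α,8α‑epoxydrim‑6‑en‑11‑ol
Conditions: NaBH4, MeOH–CH2Cl2, −40 → 0 °C
Reagents that add atoms: none
Why: borohydride reduction removes the carbonyl group that would allow cycloreversion or β‑elimination of the C8–O bond, and gives the endo hydroxymethyl group needed in step 13.

Step 13
Reactants: 16 3β‑TBSO‑5α,8α‑epoxydrim‑6‑en‑11‑ol
Product: 17 3β‑TBSO‑7β,11‑epoxydrim‑5‑en‑8α‑ol
Conditions: (+)‑camphorsulfonic acid (10 mol %), CH2Cl2, 0 °C → rt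
Reagents that add atoms: none
Why: Proposed new method: protonation of the strained bridge oxygen should ionise the allylic C5–O bond, the more congested one between two quaternary carbons, and the endo C11 hydroxyl, held beside C7 as in a norbornene iodoetherification, closes on the allyl cation from the endo face in an anti SN2′ sense, so only the C5–O bond can be exchanged, C8 keeps its oxygen and configuration and the new C7 centre is fixed by the tether; the closest known reactions are acid‑catalysed intramolecular SN2′ allylic etherification and the acid‑induced opening of 7‑oxanorbornenes.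

Step 14
Reactants: 17 3β‑TBSO‑7β,11‑epoxydrim‑5‑en‑8α‑ol
Product: 18 3β‑TBSO‑drim‑5‑ene‑8α,11‑diol
Conditions: Li (excess), EtNH2–THF, −78 °C; then NH4Cl
Reagents that add atoms: none
Why: dissolving‑metal reduction cleaves the allylic C7–O bond, which is axial and aligned with the C5=C6 π system, and the allyl anion should be protonated at the less hindered C7, leaving the trisubstituted C5=C6 bond (reductive cleavage of an allylic ether).

Step 15
Reactants: 18 3β‑TBSO‑drim‑5‑ene‑8α,11‑diol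
Product: 19 3β‑TBSO‑5α‑drimane‑8α,11‑diol
Conditions: H2 (4 atm), PtO2, EtOAc–AcOH, rt
Reagents that add atoms: none
Why: heterogeneous hydrogenation should deliver hydrogen to the α face, because the β face of C5=C6 is covered by the axial methyl groups on C4 and C10, giving 5α‑H and the trans ring fusion as in 4,4‑dimethyl‑Δ5 steroids.

Step 16
Reactants: 19 3β‑TBSO‑5α‑drimane‑8α,11‑diol
Product: 21 (11E)‑3β‑TBSO‑8α‑hydroxy‑14,15‑dinorlabd‑11‑en‑13‑one, via hydroxy aldehyde 20 (not isolated)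
Conditions: TEMPO (cat.), PhI(OAc)2, CH2Cl2, rt; then Ph3P=CHC(O)CH3, 40 °C
Reagents that add atoms: 1‑(triphenylphosphoranylidene)propan‑2‑one, CC(=O)C=P(c1ccccc1)(c1ccccc1)c1ccccc1
Why: the nitroxyl oxidation touches only the primary alcohol, and the β‑hydroxy aldehyde is trapped in the same pot by the non‑basic stabilised ylide in an E‑selective Wittig reaction before retro‑aldol cleavage or dehydration can occur.

Step 17
Reactants: 21 (11E)‑3β‑TBSO‑8α‑hydroxy‑14,15‑dinorlabd‑11‑en‑13‑one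
Product: 22 3β‑TBSO‑8α‑hydroxy‑14,15‑dinorlabdan‑13‑one
Conditions: H2 (1 atm), Pd/C, EtOAc, rt
Reagents that add atoms: none
Why: catalytic hydrogenation saturates the conjugated C11=C12 bond and leaves the ketone.

Step 18
Reactants: 22 3β‑TBSO‑8α‑hydroxy‑14,15‑dinorlabdan‑13‑one
Product: 23 3β‑TBSO‑13‑methylene‑14,15‑dinorlabdan‑8α‑ol (side chain CH2CH2C(CH3)=CH2)
Conditions: Ph3PCH3Br, KOt‑Bu (excess), THF, 0 °C → rt
Reagents that add atoms: methyltriphenylphosphonium bromide, C[P+](c1ccccc1)(c1ccccc1)c1ccccc1.[Br-]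
Why: Wittig methylenation of the unhindered methyl ketone; excess ylide covers the free tertiary hydroxyl.

Step 19
Reactants: 23 3β‑TBSO‑13‑methylene‑14,15‑dinorlabdan‑8α‑ol
Product: 24 8α‑allyloxy‑3β‑TBSO‑13‑methylene‑14,15‑dinorlabdane
Conditions: KH, allyl bromide, 18‑crown‑6 (cat.), THF, 0 °C → rt
Reagents that add atoms: allyl bromide, C=CCBr
Why: Williamson etherification of the tertiary potassium alkoxide with a small, reactive allylic halide; no other acidic or electrophilic site is present.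

Step 20
Reactants: 24 8α‑allyloxy‑3β‑TBSO‑13‑methylene‑14,15‑dinorlabdane
Product: 25 3β‑TBSO‑8α,15‑epoxylabd‑13(Z)‑ene (oxocene)
Conditions: second‑generation Grubbs catalyst RuCl2(=CHPh)(H2IMes)(PCy3) (10 mol %), toluene (2 mM), 80 °C
Reagents that add atoms: none
Why: ring‑closing metathesis between the allyl ether and the 1,1‑disubstituted alkene should close the eight‑membered ring, helped by the gauche, trans‑diequatorial attachment at C8 and C9; the ring size enforces the Z alkene.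

Step 21
Reactants: 25 3β‑TBSO‑8α,15‑epoxylabd‑13(Z)‑ene
Product: 26 8α,15‑epoxylabd‑13(Z)‑en‑3β‑ol
Conditions: Bu4NF, THF, 50 °C
Reagents that add atoms: none
Why: fluoride cleaves the silyl ether; the ether and alkene are inert.

Step 22
Reactants: 26 8α,15‑epoxylabd‑13(Z)‑en‑3β‑ol
Product: 27 8α,15‑epoxylabd‑13(Z)‑en‑3‑one
Conditions: Dess–Martin periodinane, CH2Cl2, rt
Reagents that add atoms: none
Why: mild oxidation of the only hydroxyl group to the ketone.

Step 23
Reactants: 27 8α,15‑epoxylabd‑13(Z)‑en‑3‑one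
Product: 28 8α,15‑epoxylabd‑13(Z)‑en‑3α‑ol
Conditions: LiBH(s‑Bu)3, THF, −78 °C; H2O
Reagents that add atoms: none
Why: the bulky hydride attacks the 4,4‑dimethyl‑3‑ketone along the equatorial direction and should give the axial 3α‑alcohol (sterically controlled ketone reduction).

Step 24
Reactants: 28 8α,15‑epoxylabd‑13(Z)‑en‑3α‑ol
Product: 29 3β‑bromo‑8α,15‑epoxylabd‑13(Z)‑ene
Conditions: PPh3, CBr4, CH2Cl2, 0 °C → rt
Reagents that add atoms: carbon tetrabromide, BrC(Br)(Br)Br
Why: Appel reaction, in which bromide displaces the axial alkoxyphosphonium group by SN2 with inversion to give the equatorial 3β‑bromide.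

Step 25
Reactants: 29 3β‑bromo‑8α,15‑epoxylabd‑13(Z)‑ene
Product: 30 (3S,5R,8R,9R,10S,13R,14S)‑3‑bromo‑8,15:13,14‑diepoxylabdane (target)
Conditions: dimethyldioxirane in acetone, CH2Cl2, −20 → 0 °C
Reagents that add atoms: dimethyldioxirane, CC1(C)OO1
Why: concerted syn epoxidation under neutral conditions; the oxocene should fold towards the α side, away from the axial C8 methyl (C15 anti to that methyl, C12 anti to C10), so the oxidant reaches the exposed convex face of C13=C14, which corresponds to the (13R,14S) epoxide.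

Compound list
1 | 2‑methylfuran | Cc1ccco1 | starting material
2 | ethyl 2‑bromo‑2‑methylpropanoate | CCOC(=O)C(C)(C)Br | starting material
3 | ethyl 2‑methyl‑2‑(5‑methylfuran‑2‑yl)propanoate | CCOC(=O)C(C)(C)c1ccc(C)o1 | intermediate
4 | N‑methoxy‑N,2‑dimethyl‑2‑(5‑methylfuran‑2‑yl)propanamide (not isolated) | CON(C)C(=O)C(C)(C)c1ccc(C)o1 | intermediate
5 | 3‑methyl‑3‑(5‑methylfuran‑2‑yl)butan‑2‑one | CC(=O)C(C)(C)c1ccc(C)o1 | intermediate
6 | 3‑methylbut‑2‑en‑1‑ol | CC(C)=CCO | starting material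
7 | tert‑butyldimethyl[(3‑methylbut‑2‑en‑1‑yl)oxy]silane | CC(C)=CCO[Si](C)(C)C(C)(C)C | intermediate
8 | (E)‑4‑[(tert‑butyldimethylsilyl)oxy]‑2‑methylbut‑2‑en‑1‑ol | OC/C(C)=C/CO[Si](C)(C)C(C)(C)C | intermediate
9 | (E)‑[(4‑bromo‑3‑methylbut‑2‑en‑1‑yl)oxy](tert‑butyl)dimethylsilane | BrC/C(C)=C/CO[Si](C)(C)C(C)(C)C | intermediate
10 | (E)‑8‑[(tert‑butyldimethylsilyl)oxy]‑2,6‑dimethyl‑2‑(5‑methylfuran‑2‑yl)oct‑6‑en‑3‑one | Cc1ccc(o1)C(C)(C)C(=O)CC/C(C)=C/CO[Si](C)(C)C(C)(C)C | intermediate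
11 | (3S,6E)‑8‑[(tert‑butyldimethylsilyl)oxy]‑2,6‑dimethyl‑2‑(5‑methylfuran‑2‑yl)oct‑6‑en‑3‑ol | Cc1ccc(o1)C(C)(C)[C@@H](O)CC/C(C)=C/CO[Si](C)(C)C(C)(C)C | intermediate
12 | (3S,6E)‑3,8‑bis[(tert‑butyldimethylsilyl)oxy]‑2,6‑dimethyl‑2‑(5‑methylfuran‑2‑yl)oct‑6‑ene | Cc1ccc(o1)C(C)(C)[C@@H](O[Si](C)(C)C(C)(C)C)CC/C(C)=C/CO[Si](C)(C)C(C)(C)C | intermediate
13 | (2E,6S)‑6‑[(tert‑butyldimethylsilyl)oxy]‑3,7‑dimethyl‑7‑(5‑methylfuran‑2‑yl)oct‑2‑en‑1‑ol | Cc1ccc(o1)C(C)(C)[C@@H](O[Si](C)(C)C(C)(C)C)CC/C(C)=C/CO | intermediate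
14 | (2E,6S)‑6‑[(tert‑butyldimethylsilyl)oxy]‑3,7‑dimethyl‑7‑(5‑methylfuran‑2‑yl)oct‑2‑enal | Cc1ccc(o1)C(C)(C)[C@@H](O[Si](C)(C)C(C)(C)C)CC/C(C)=C/C=O | intermediate
15 | 3β‑TBSO‑5α,8α‑epoxydrim‑6‑en‑11‑al (cycloadduct) | CC1(C)[C@@H](O[Si](C)(C)C(C)(C)C)CC[C@]2(C)[C@@H](C=O)[C@@]3(C)C=C[C@@]12O3 | intermediate
16 | 3β‑TBSO‑5α,8α‑epoxydrim‑6‑en‑11‑ol | CC1(C)[C@@H](O[Si](C)(C)C(C)(C)C)CC[C@]2(C)[C@@H](CO)[C@@]3(C)C=C[C@@]12O3 | intermediate
17 | 3β‑TBSO‑7β,11‑epoxydrim‑5‑en‑8α‑ol | CC1(C)[C@@H](O[Si](C)(C)C(C)(C)C)CC[C@]2(C)[C@H]3CO[C@@H](C=C12)[C@@]3(C)O | intermediate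
18 | 3β‑TBSO‑drim‑5‑ene‑8α,11‑diol | CC1(C)[C@@H](O[Si](C)(C)C(C)(C)C)CC[C@]2(C)[C@@H](CO)[C@](C)(O)CC=C12 | intermediate
19 | 3β‑TBSO‑5α‑drimane‑8α,11‑diol | CC1(C)[C@@H](O[Si](C)(C)C(C)(C)C)CC[C@]2(C)[C@@H](CO)[C@](C)(O)CC[C@@H]12 | intermediate
20 | 3β‑TBSO‑8α‑hydroxy‑5α‑driman‑11‑al (not isolated) | CC1(C)[C@@H](O[Si](C)(C)C(C)(C)C)CC[C@]2(C)[C@@H](C=O)[C@](C)(O)CC[C@@H]12 | intermediate
21 | (11E)‑3β‑TBSO‑8α‑hydroxy‑14,15‑dinorlabd‑11‑en‑13‑one | CC1(C)[C@@H](O[Si](C)(C)C(C)(C)C)CC[C@]2(C)[C@@H](/C=C/C(C)=O)[C@](C)(O)CC[C@@H]12 | intermediate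
22 | 3β‑TBSO‑8α‑hydroxy‑14,15‑dinorlabdan‑13‑one | CC1(C)[C@@H](O[Si](C)(C)C(C)(C)C)CC[C@]2(C)[C@@H](CCC(C)=O)[C@](C)(O)CC[C@@H]12 | intermediate
23 | 3β‑TBSO‑13‑methylene‑14,15‑dinorlabdan‑8α‑ol | CC1(C)[C@@H](O[Si](C)(C)C(C)(C)C)CC[C@]2(C)[C@@H](CCC(C)=C)[C@](C)(O)CC[C@@H]12 | intermediate
24 | 8α‑allyloxy‑3β‑TBSO‑13‑methylene‑14,15‑dinorlabdane | CC1(C)[C@@H](O[Si](C)(C)C(C)(C)C)CC[C@]2(C)[C@@H](CCC(C)=C)[C@](C)(OCC=C)CC[C@@H]12 | intermediate
25 | 3β‑TBSO‑8α,15‑epoxylabd‑13(Z)‑ene | CC1(C)[C@@H](O[Si](C)(C)C(C)(C)C)CC[C@]2(C)[C@H]3CC/C(C)=C\CO[C@]3(C)CC[C@@H]12 | intermediate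
26 | 8α,15‑epoxylabd‑13(Z)‑en‑3β‑ol | CC1(C)[C@@H](O)CC[C@]2(C)[C@H]3CC/C(C)=C\CO[C@]3(C)CC[C@@H]12 | intermediate
27 | 8α,15‑epoxylabd‑13(Z)‑en‑3‑one | CC1(C)C(=O)CC[C@]2(C)[C@H]3CC/C(C)=C\CO[C@]3(C)CC[C@@H]12 | intermediate
28 | 8α,15‑epoxylabd‑13(Z)‑en‑3α‑ol | CC1(C)[C@H](O)CC[C@]2(C)[C@H]3CC/C(C)=C\CO[C@]3(C)CC[C@@H]12 | intermediate
29 | 3β‑bromo‑8α,15‑epoxylabd‑13(Z)‑ene | CC1(C)[C@@H](Br)CC[C@]2(C)[C@H]3CC/C(C)=C\CO[C@]3(C)CC[C@@H]12 | intermediate
30 | (3S,5R,8R,9R,10S,13R,14S)‑3‑bromo‑8,15:13,14‑diepoxylabdane | CC1(C)[C@@H](Br)CC[C@]2(C)[C@H]3CC[C@@]4(C)O[C@H]4CO[C@]3(C)CC[C@@H]12 | target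

Total step count: 25.
Longest linear sequence: 23 steps (steps 3–5 and 6–25, from prenol); steps 1 and 2 form the furyl ketone branch, which joins at step 6.

Steps most likely to fail

1. Step 13 (carries the label).
   - What may go wrong: ionisation of the other bridgehead bond (C8–O) followed by elimination, a 1,2‑methyl shift from C8 to C7 in the allyl cation before the hydroxyl closes, or an equilibrium that does not favour the rearranged ether.
   - Fallback with known chemistry, from 16 back to 19: 16 is epoxidised on the exo (α) face with mCPBA, and the exo‑6,7‑epoxide F1 is opened in the same pot by the endo C11 hydroxyl at C7 (neighbouring‑group opening, as for norbornene epoxides) to give the 6α‑hydroxy‑7β,11‑ether F2, which still holds the bridge. Dess–Martin oxidation gives the 6‑ketone F3, in which both the C5–O bridge bond and the C7–O ether bond are α to the carbonyl. Excess SmI2 in THF–MeOH cleaves both (reductive cleavage of α‑alkoxy ketones, known for 7‑oxanorbornan‑2‑ones) and, after base equilibration of C5 to the trans ring fusion, should give the 8α,11‑dihydroxy‑5α‑6‑ketone F4. Its tosylhydrazone F5 is reduced with catecholborane/NaOAc to 19. This replaces steps 13–15 and avoids hydrogenating the hindered C5=C6 bond.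

2. Step 11 (key step).
   - What may go wrong: slow bond formation between the three adjacent fully substituted carbons C4, C5 and C10, cycloreversion on warming or during work‑up, E/Z isomerisation of the complexed enal, Lewis‑acid opening of the adduct, or weak discrimination between the two furan faces.
   - Fallback inside the same disconnection, from 14 back to 15 (a cationic dienophile in place of the Lewis‑acid‑complexed enal): 14 is converted with 1,2‑bis(trimethylsilyloxy)ethane and catalytic TMSOTf at −78 °C into the dioxolane F6. A stoichiometric amount of TMSOTf then opens the acetal to an alkoxy‑substituted allyl cation, a far stronger dienophile that should add to the furan at −78 °C (ionic Diels–Alder reaction) and reclose to the adduct dioxolane F7, which has no activated carbonyl through which to revert. Mild hydrolysis (PPTS, wet acetone) gives 15, which is taken directly into step 12.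

3. Step 24.
   - What may go wrong: anti elimination of the axial alkoxyphosphonium group with the axial 2β‑hydrogen to the 2‑ene, or migration of the antiperiplanar 4β‑methyl group, instead of substitution at the neopentyl‑type carbon.
   - Fallback, from 27 back to 29: ketone 27 is condensed with hydrazine to the hydrazone F8, which CuBr2/LiOt‑Bu oxidises to the 3,3‑dibromide F9. One bromine is then removed with Bu3SnH (1 equiv)/Et3B at −78 °C; the α‑bromo radical should take hydrogen along the axial direction on the α face, leaving the remaining bromine equatorial (3β), which is 29.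

Further compounds
F1 | step 13 | 3β‑TBSO‑5α,8α:6α,7α‑diepoxydriman‑11‑ol (exo‑epoxide) | CC1(C)[C@@H](O[Si](C)(C)C(C)(C)C)CC[C@]2(C)[C@@H](CO)[C@@]3(C)[C@@H]4O[C@@H]4[C@@]12O3
F2 | step 13 | 3β‑TBSO‑5α,8α:7β,11‑diepoxydriman‑6α‑ol | CC1(C)[C@@H](O[Si](C)(C)C(C)(C)C)CC[C@]2(C)[C@H]3CO[C@H]4[C@H](O)[C@@]12O[C@@]34C
F3 | step 13 | 3β‑TBSO‑5α,8α:7β,11‑diepoxydriman‑6‑one | CC1(C)[C@@H](O[Si](C)(C)C(C)(C)C)CC[C@]2(C)[C@H]3CO[C@H]4C(=O)[C@@]12O[C@@]34C
F4 | step 13 | 3β‑TBSO‑8α,11‑dihydroxy‑5α‑driman‑6‑one | CC1(C)[C@@H](O[Si](C)(C)C(C)(C)C)CC[C@]2(C)[C@@H](CO)[C@](C)(O)CC(=O)[C@@H]12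
F5 | step 13 | tosylhydrazone of F4 | CC1(C)[C@@H](O[Si](C)(C)C(C)(C)C)CC[C@]2(C)[C@@H](CO)[C@](C)(O)CC(=NNS(=O)(=O)c3ccc(C)cc3)[C@@H]12
F6 | step 11 | 2‑[(1E,5S)‑5‑[(tert‑butyldimethylsilyl)oxy]‑2,6‑dimethyl‑6‑(5‑methylfuran‑2‑yl)hept‑1‑en‑1‑yl]‑1,3‑dioxolane | Cc1ccc(o1)C(C)(C)[C@@H](O[Si](C)(C)C(C)(C)C)CC/C(C)=C/C1OCCO1
F7 | step 11 | ethylene acetal of 15 | CC1(C)[C@@H](O[Si](C)(C)C(C)(C)C)CC[C@]2(C)[C@@H](C4OCCO4)[C@@]3(C)C=C[C@@]12O3
F8 | step 24 | hydrazone of 27 | CC1(C)C(=NN)CC[C@]2(C)[C@H]3CC/C(C)=C\CO[C@]3(C)CC[C@@H]12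
F9 | step 24 | 3,3‑dibromo‑8α,15‑epoxylabd‑13(Z)‑ene | CC1(C)C(Br)(Br)CC[C@]2(C)[C@H]3CC/C(C)=C\CO[C@]3(C)CC[C@@H]12
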